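I watched the fraction left.

| flask | starting complex | incoming ligand | remark | time |
|---|---|---|---|---|
| east | 0.020 M | 0.026 M | run made earlier |  |
| north-west | 0.020 M | 0.028 M | run made earlier |  |
| delta | 0.020 M | 0.0190 M |  | 5.0 min |
| theta | 0.020 M | 0.0250 M |  | 5.0 min |

| run | time / min | starting complex / % | complex with one exchanged / % | side product B / % | complex with two exchanged / % | complex with four exchanged / % |
|---|---|---|---|---|---|---|
| east | 0.417 | 80.8 | 16.1 | 0.8 | 1.4 | 0.4 |
| east | 1.33 | 54.4 | 35.7 | 5.6 | 6.7 | 0 |
| east | 2.50 | 35.8 | 42.4 | 8.0 | 7.9 | 0 |
| east | 4.00 | 23.7 | 44.7 | 10.5 | 12.4 | 0 |
| east | 5.00 | 17.2 | 43.4 | 15.1 | 13.7 | 0.2 |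
| north-west | 1.00 | 60.6 | 31.4 | 3.1 | 2.9 | 0 |
| north-west | 2.00 | 40.0 | 42.6 | 5.5 | 7.8 | 0.9 |
| north-west | 3.00 | 29.0 | 43.3 | 10.5 | 10.5 | 0 |
| north-west | 4.00 | 22.2 | 43.3 | 11.1 | 13.1 | 0 |
| north-west | 5.00 | 16.3 | 43.4 | 16.3 | 13.7 | 0 |

(each reading ± 1 percentage point)

- which of these there is most of at the end, counted by the starting complex in it, delta (complex with one exchanged / side product B / starting complex / complex with two exchanged)
- which of these there is most of at the end, counted by the starting complex in it, theta (complex with one exchanged / side product B / starting complex / complex with two exchanged)
- the largest of these amounts at the end, in percent of the starting complex charged, delta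
- the largest of these amounts at the end, in percent of the starting complex charged, theta

- a reading or a percentage of complex with four exchanged counts all its forms, free or not

I read the east run in stages. In the first instants, at 0.417 min, 80.8 % of the starting complex stood, and the first exchange was the busy step: complex with one exchanged, at 16.1 %, was more than side product B and complex with two exchanged. By the middle, at 2.50 min, starting complex was down to 35.8 %. From there to 5.00 min east lost far more starting complex, 19 percentage points, than complex with one exchanged gained, 1 point, while the readings of side product B and complex with two exchanged rose. At the end of east side product B read 15.1 %, complex with two exchanged 13.7 %, and complex with one exchanged 43.4 %, which I kept as my rough figure for both new flasks.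

For starting complex I worked with the fraction left. East gave 13.5 /M/min and north-west 13.0 /M/min, with mean 13.2 /M/min. This mean is the loss constant, minus the logarithm of the fraction left, divided by charged [incoming ligand] and by time, an apparent second-order rate constant. East read at 2.50 min gives 15.8 /M/min, more than at 5.00 min, so I applied the constant at 5.00 min, the time asked of the new flasks.

My estimate from it was 28.4 % of starting complex left in delta and 19.1 % in theta, so I put complex with one exchanged on top of both.

The forecast named complex with one exchanged for delta at 43.5 % and complex with one exchanged for theta at 43.5 %, holding for delta that “less ligand also slows its onward conversion”. Its figures are for complex with one exchanged, and those from my loss constant are for starting complex.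

Delta ended with complex with one exchanged largest at 41.9 %, and theta with complex with one exchanged largest at 43.5 %, as the forecast said. Starting complex stood at 28.4 % in delta and 18.5 % in theta.

    starting complex + incoming ligand → leaving ligand + complex with one exchanged (k = 0.330 /M/s)
    complex with one exchanged + incoming ligand → leaving ligand + complex with two exchanged (k = 0.180 /M/s)
    complex with two exchanged + incoming ligand → leaving ligand + complex with three exchanged (k = 0.410 /M/s)
    complex with three exchanged + incoming ligand → leaving ligand + complex with four exchanged (k = 0.0100 /M/s)
    complex with three exchanged → side product A (k = 0.0300 /s)
    leaving ligand + starting complex → side product B (k = 0.140 /M/s)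
    complex with four exchanged + incoming ligand ⇌ idle adduct, settled at all times (K = 48.0 /M)

In delta, side product A stood at 3.94 % after 5.00 min, yet its formation made no difference to complex with one exchanged at that time. The neighbouring flask is theta with 0.015 M of incoming ligand, 0.750 equiv. The loss constant gives 37.0 % of starting complex left there, and that flask held 37.5 %, with side product B at 14.6 % and complex with one exchanged largest at 38.6 %.

The numbers in the tables are simulated for an exercise; scatter was added.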